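The earlier runs and the new flask were computed for an exercise; noise was put on by code.

When does this flask hold most target, and how much?

| flask | substrate | reagent | free catalyst | second catalyst | remark | time |
|---|---|---|---|---|---|---|
| delta | 0.10 M (fed, over 4.0 h) | 0.095 M | 0.29 mM | 0.10 mM | run made earlier |  |
| eta | 0.10 M (fed, over 4.0 h) | 0.095 M | 0.29 mM | 0.40 mM | run made earlier |  |
| theta | 0.15 M (fed, over 4.0 h) | 0.095 M | 0.29 mM | 0.20 mM | run made earlier |  |
| flask | 0.10 M (fed, over 4.0 h) | 0.0950 M | 0.29 mM | 0.20 mM |  | 5.0 d |

| run | time / d | target / % |
|---|---|---|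
| delta | 0.0556 | 1.4 |
| delta | 0.125 | 15.4 |
| delta | 0.250 | 34.3 |
| delta | 0.625 | 18.1 |
| delta | 1.25 | 3.8 |
| delta | 3.00 | 0 |
| delta | 6.00 | 0 |
| eta | 0.0556 | 10.1 |
| eta | 0.125 | 33.7 |
| eta | 0.250 | 46.0 |
| eta | 0.625 | 19.1 |
| eta | 1.25 | 3.6 |
| eta | 3.00 | 0 |
| eta | 6.00 | 0.5 |
| theta | 0.0556 | 5.7 |
| theta | 0.208 | 33.2 |
| theta | 0.625 | 10.9 |
| theta | 2.08 | 0 |
| theta | 6.00 | 0 |

(readings scatter by 1 percentage point)

- when, up to 5.0 d, the flask holds most target
- the amount of target, in percent of the substrate charged, at that time

- the numbers in the tables scatter with a standard deviation of 1 percentage point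
- percentages count the whole charge, also what has not yet gone in

I build the flask up one process at a time. With the main step by itself, taking one reagent per substrate, the limiting reagent is the reagent, charged at 95.0% of the substrate, which is less than the whole charge. Now add the feed, which ends at 0.17 d, and the loss of target. Delta drops from 18.1% at 0.625 d to 3.8% at 1.25 d, a read decay of 2.50 d⁻¹, or a half-life of 0.278 d. That is longer than the feed, so I expect the peak soon after the feed ends.

Last comes the second catalyst. Delta reads 34.3% at 0.250 d and eta 46.0%, two doublings apart, which gives a doubling gain, the rise in target per doubling of second catalyst, of 5.9 percentage points. This flask has twice delta's second catalyst and half eta's, so it is the symmetric point, the zero of my scale. One gain above delta, I reckon 40.1% near 0.250 d.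

The forecast says 41% (37% to 45%) at 0.23 d (0.18 d to 0.29 d): “so I interpolate on a log scale”. My height is lower than that.

The flask gives 41.4% at 0.241 d, inside both ranges.

    substrate + free catalyst → free catalyst + intermediate (k = 14200 M⁻¹ h⁻¹)
    reagent + second catalyst + intermediate → second catalyst + target (k = 28500 M⁻² h⁻¹)
    free catalyst + target → free catalyst + over-reaction product (k = 574 M⁻¹ h⁻¹)

That is 1.3 points above my zero, with a single reading scattering by 1 point. At the best time this flask also holds 21.3% as over-reaction product. A run without that step peaks at 94.8% instead of 41.4%, the largest single effect on the height . Yet delta, eta and this flask carry the same free catalyst , so that loss already sits in both ends of my scale.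

A neighbouring flask with 8.0 × 10⁻⁴ M of second catalyst has twice eta's, so one gain above eta gives 51.9%. Computed, that neighbouring flask peaks at 53.9%.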